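Assumption: (2E,4E,6E)-2,7-dimethylocta-2,4,6-trienedial (21) and triethyl (E)-3-methyl-4-phosphonocrotonate (11) are taken as commercial, geometrically pure materials. Carotenoid locants (C1–C15, primed for the right half) are used for all intermediates.

## The problem

The target is an all-E C40 carotenoid, (3S,5R,6S,3'S,5'R,8'R)-5',8'-epoxy-5,6,5',8'-tetrahydro-β,β-carotene-3,5,6,3'-tetrol. An octaene chain (C7 to C10') joins two different end groups: a 3,5,6-triol cyclohexane on the left, and on the right a 3'-hydroxycyclohexane fused to a 2,5-dihydrofuran (O, C5', C6', C7', C8'). Because the ends differ, the chain has to be built by two separate E-selective olefinations around a central C10 unit.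

There are six stereocentres. C3 and C3' have the same sense and can come from one chiral ring ketone. C5, C6 and C5' are fully substituted carbinol carbons that sit 1,3 to C3, too remote for dependable substrate control, so one reagent-controlled step is needed. C8' is a secondary, doubly allylic ether carbon whose C9' arm is trans to the C5' methyl.

Two groups limit the late chemistry. The tertiary allylic C6 hydroxyl ionises in acid and would close to a second furanoid, and the C8'–O bond ionises in acid and epimerises C8'. After the end groups exist, only neutral or basic steps are allowed, and the polyene must be kept from light and oxygen.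

The feature that opens the route is that the C5/C6 cis-diol has exactly the configuration of a 5,6-epoxide trans to the C3 oxygen in which the C6–O bond has been replaced with retention. C6 is allylic to the C7=C8 alkene, and neither neighbour (C1, C5) carries hydrogen. The right-hand dihydrofuran is what the same epoxide gives when its C6–O bond ionises and the C5 oxygen closes on C8. One epoxide can therefore serve both ends, provided a retentive opening at C6 is found for the left half.

## Retrosynthesis

**29 to 28.** The two O–Si bonds at C3 and C3' are cut last. Fluoride is the one deprotection that both the tertiary allylic alcohol and the furanoid ether tolerate, so 28 carries silyl ethers only on the secondary hydroxyls and the 5,6-diol is left free.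

**28 to 17 and 26.** The C11=C12 double bond is cut, giving the left C15 dienal 17 and the right C25 phosphonate 26. A cut at C15=C15' would need two further chain extensions on each half. Making the left half the nucleophile would put two free tertiary hydroxyls on the carbanion partner. The forward Horner–Wadsworth–Emmons reaction must be E-selective and must not epimerise C8'.

**26 to 20 and 24.** The C11'=C12' double bond is cut, giving furanoid C15 enal 20 and the symmetric C10 bisphosphonate 24. Compound 24 comes from commercial dialdehyde 21 through diol 22 and dibromide 23. One C10 reagent serves both junctions; the forward reaction has to stop after one olefination.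

**17 to 16 to 15.** These are oxidation-level changes only. The aldehyde is traced to the primary alcohol of triol 16, and 16 to the ester carbonate 15. One hydride reagent reduces the ester and cleaves the carbonate, so the diol needs no separate deprotection.

**15 to 13 and 14 (key).** The C6–O bond of the cyclic carbonate and the carbonate C–O bond at the C5 oxygen are cut, giving epoxy dienoate 13 and carbon dioxide 14. Acid hydrolysis of the epoxide would attack C6 through a cation, with scrambling and furanoid formation. A π-allyl palladium double inversion returns oxygen to C6 on the face the epoxide oxygen left. The whole C5/C6 problem is thereby reduced to the configuration of one epoxide.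

**20 to 19 to 18 to 13.** The O–C8' bond of the dihydrofuran is cut, giving back the same epoxide 13 through ester 18 and alcohol 19. The forward acid rearrangement keeps C5' but does not control C8', so a separation is accepted here in return for a one-step entry from the shared intermediate.

**13 to 10 and 11.** The C7=C8 double bond is cut, giving epoxy aldehyde 10 and phosphonocrotonate 11. The aldehyde has a quaternary α-carbon, so it cannot enolise, and the C5 phosphonate brings C8–C11 with the ester in place.

**10 to 9 to 8.** The two epoxide C–O bonds are cut, giving allylic alcohol 8. Epoxidising at this stage, and not on a C15 trienoate with a peracid, allows a titanium tartrate catalyst to choose the face; the remote C3 silyl ether alone gives only a modest bias.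

**8 to 7 to 6 to 4.** The C6–C7 bond is cut. The hydroxymethyl carbon comes from carbon monoxide by carbonylation of enol triflate 6, and 6 comes regiospecifically from ketone 4, which has only one enolisable side.

**4 to 3 to 2 to 1.** The C3 oxygen stereocentre is traced to ketoisophorone 1. An ene-reductase sets the methyl-bearing centre of 2, that centre directs the hydride reduction to 3, and it is erased again when 6 is formed.

## Roads not taken

**Alternative 1:** The O–C8' bond is cut, back to allenic acetate A2 (C6'=C7'=C8' allene with a free C5' hydroxyl). In the forward step Ph3PAuCl with AgBF4 (monovalent gold) activates the allene, the hydroxyl adds to C8' in a 5-endo closure, and the allene axis is translated into the C8' centre, giving furanoid acetate A1.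

- Merits: it controls C8', the one stereocentre the chosen plan leaves to separation, under mild neutral conditions.
- Weak points: the difficulty moves to A2. Its axis must be set, usually by SN2' hydride opening of a 5,6-epoxy-7-yne, so the epoxide is still needed and the right half becomes several steps longer. Gold can erode the axis through allyl-cation-like intermediates at a tertiary carbinol.
- Comparison: the left half still needs its own answer. If separation of the C8' epimers at 18 proved impractical, this road would be taken for the right half. The chosen plan sets against it a single step from 13 to 18, recycling of the unwanted epimer by re-equilibration, and a common precursor for both ends.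

Key step: step 10

## Route

Step 1
Reactants: 1 ketoisophorone (2,6,6-trimethylcyclohex-2-ene-1,4-dione)
Product: 2 (6R)-2,2,6-trimethylcyclohexane-1,4-dione
Conditions: ene-reductase OYE2 (old yellow enzyme), NADP+ (cat.), glucose dehydrogenase, D-glucose, phosphate buffer pH 6.5, 25 °C
Reagents that add atoms: none
Why: Ene-reductase conjugate reduction of the enedione C=C with hydride from NADPH recycled by glucose dehydrogenase; the enzyme sets the methyl-bearing carbon as R, the same reduction that fermenting baker's yeast performs on this substrate, and the slightly acidic buffer limits enolisation of the product.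

Step 2
Reactants: 2 (6R)-2,2,6-trimethylcyclohexane-1,4-dione
Product: 3 (4R,6R)-4-hydroxy-2,2,6-trimethylcyclohexan-1-one
Conditions: LiBH(s-Bu)3 (1.05 equiv), THF, −78 °C; then H2O
Reagents that add atoms: none
Why: Hydride reduction with a bulky trialkylborohydride; the C1 carbonyl is shielded by its quaternary and methyl-bearing neighbours, and at C4 axial approach is blocked by the axial C2 methyl, so equatorial delivery should give the axial alcohol trans to the C6 methyl (4R), as with 3,3,5-trimethylcyclohexanone.

Step 3
Reactants: 3 (4R,6R)-4-hydroxy-2,2,6-trimethylcyclohexan-1-one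
Product: 4 (4R,6R)-4-(tert-butyldimethylsilyloxy)-2,2,6-trimethylcyclohexan-1-one
Conditions: TBSCl, imidazole, DMF, rt
Reagents that add atoms: tert-butyldimethylsilyl chloride, CC(C)(C)[Si](C)(C)Cl
Why: Standard silylation of a secondary alcohol; the ether has to survive base, hydride, peroxide, palladium and mild acid, and it comes off with fluoride at the end.

Step 4
Reactants: 4 (4R,6R)-4-(tert-butyldimethylsilyloxy)-2,2,6-trimethylcyclohexan-1-one
Product: 6 (4R)-4-(tert-butyldimethylsilyloxy)-2,6,6-trimethylcyclohex-1-en-1-yl trifluoromethanesulfonate, via lithium enolate 5 (not isolated)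
Conditions: LiN(i-Pr)2, THF, −78 °C; then PhNTf2, −78 °C → rt
Reagents that add atoms: N-phenylbis(trifluoromethanesulfonimide), O=S(=O)(N(c1ccccc1)S(=O)(=O)C(F)(F)F)C(F)(F)F
Why: Enolate formation and O-triflation; only the methyl-bearing α-carbon carries hydrogen, so a single tetrasubstituted enol triflate should form, and the auxiliary methyl stereocentre is erased after it has directed step 2.

Step 5
Reactants: 6 (4R)-4-(tert-butyldimethylsilyloxy)-2,6,6-trimethylcyclohex-1-en-1-yl trifluoromethanesulfonate
Product: 7 methyl (4R)-4-(tert-butyldimethylsilyloxy)-2,6,6-trimethylcyclohex-1-ene-1-carboxylate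
Conditions: Pd(OAc)2 (5 mol %), PPh3, Et3N, CO (1 atm), MeOH/DMF, 60 °C
Reagents that add atoms: carbon monoxide, [C-]#[O+]; methanol, CO
Why: Palladium-catalysed alkoxycarbonylation of an enol triflate (oxidative addition, CO insertion, methanolysis), a reaction well established for hindered cyclohexenyl triflates.

Step 6
Reactants: 7 methyl (4R)-4-(tert-butyldimethylsilyloxy)-2,6,6-trimethylcyclohex-1-ene-1-carboxylate
Product: 8 [(4R)-4-(tert-butyldimethylsilyloxy)-2,6,6-trimethylcyclohex-1-en-1-yl]methanol
Conditions: i-Bu2AlH, CH2Cl2, −78 → 0 °C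
Reagents that add atoms: none
Why: 1,2-Reduction of the conjugated ester to the allylic alcohol with i-Bu2AlH; conjugate reduction is not expected at a tetrasubstituted β-carbon.

Step 7
Reactants: 8 [(4R)-4-(tert-butyldimethylsilyloxy)-2,6,6-trimethylcyclohex-1-en-1-yl]methanol
Product: 9 [(1R,4S,6R)-4-(tert-butyldimethylsilyloxy)-2,2,6-trimethyl-7-oxabicyclo[4.1.0]heptan-1-yl]methanol
Conditions: Ti(O-i-Pr)4, D-(−)-diethyl tartrate, t-BuOOH, 4 Å MS, CH2Cl2, −20 °C
Reagents that add atoms: tert-butyl hydroperoxide, CC(C)(C)OO
Why: Sharpless asymmetric epoxidation of a primary allylic alcohol; the empirical face rule assigns the D-(−)-tartrate to the ring face opposite the C3 silyloxy group, so C5 and C6 should be set as the epoxide trans to the C3 oxygen under reagent control, not by the weak bias of the remote silyl ether.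

Step 8
Reactants: 9 [(1R,4S,6R)-4-(tert-butyldimethylsilyloxy)-2,2,6-trimethyl-7-oxabicyclo[4.1.0]heptan-1-yl]methanol
Product: 10 (1S,4S,6R)-4-(tert-butyldimethylsilyloxy)-2,2,6-trimethyl-7-oxabicyclo[4.1.0]heptane-1-carbaldehyde
Conditions: Pr4N[RuO4] (5 mol %), N-methylmorpholine N-oxide, 4 Å MS, CH2Cl2, rt
Reagents that add atoms: none
Why: Ley–Griffith oxidation of the primary alcohol; the α-carbon is quaternary, so the epoxy aldehyde can neither epimerise nor eliminate.

Step 9
Reactants: 10 (1S,4S,6R)-4-(tert-butyldimethylsilyloxy)-2,2,6-trimethyl-7-oxabicyclo[4.1.0]heptane-1-carbaldehyde; 11 triethyl (E)-3-methyl-4-phosphonocrotonate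
Product: 13 ethyl (2E,4E)-3-methyl-5-[(1S,4S,6R)-4-(tert-butyldimethylsilyloxy)-2,2,6-trimethyl-7-oxabicyclo[4.1.0]heptan-1-yl]penta-2,4-dienoate, via lithiated phosphonocrotonate 12 (not isolated)
Conditions: 11, n-BuLi, THF/DMPU, −78 °C; then 10, −78 → 0 °C
Reagents that add atoms: none
Why: Horner–Wadsworth–Emmons olefination with the vinylogous phosphonate; the stabilised anion should give the E C7=C8 bond, low temperature with DMPU keeps the C9=C10 bond E, and the epoxide is not attacked by the soft carbanion.

Step 10
Reactants: 13 ethyl (2E,4E)-3-methyl-5-[(1S,4S,6R)-4-(tert-butyldimethylsilyloxy)-2,2,6-trimethyl-7-oxabicyclo[4.1.0]heptan-1-yl]penta-2,4-dienoate; 14 carbon dioxide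
Product: 15 ethyl (2E,4E)-5-[(3aS,6S,7aR)-6-(tert-butyldimethylsilyloxy)-4,4,7a-trimethyl-2-oxohexahydro-1,3-benzodioxol-3a-yl]-3-methylpenta-2,4-dienoate
Conditions: Pd(PPh3)4 (5 mol %), CO2 (5 bar), THF, 25 °C; filtration through silica before venting
Reagents that add atoms: none
Why: Zerovalent palladium coordinates the C7=C8 alkene and ionises the allylic C6–O bond with inversion, giving a π-allyl complex of divalent palladium (C6–C7–C8) that carries a C5 alkoxide; the alkoxide captures CO2 and the carbonate oxygen then attacks C6 anti to the metal, which releases the catalyst. The closest known reaction is the palladium-catalysed coupling of vinyl epoxides with CO2 to vinyl-substituted cyclic carbonates (a Tsuji–Trost-type double inversion), known also where the allylic epoxide carbon is fully substituted. The 1,3-dioxolan-2-one closes in a 5-exo mode on the allyl terminus C6; closure at C8 would need a seven-membered ring, and direct attack of the C5 alkoxide on C8 would be an endo closure with the whole allyl unit inside a five-membered ring. The one stereocentre made here, C6, is controlled by the two successive inversions (net retention) and reinforced by the preference for a cis-fused bicyclic carbonate, so the epoxide trans to the C3 oxygen should become the (5R,6S) cis-diol carbonate while C5 keeps its oxygen throughout. The step needs retention at C6 and closure at C6 instead of C8; the tether length, the anti,anti sequence and CO2 pressure (fast carboxylation of the alkoxide) secure both, and because C1 and C5 carry no hydrogen there is no β-hydride route to a dienol. The product is itself an allylic carbonate that the catalyst could re-ionise, so the palladium is removed before the CO2 atmosphere is released.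

Step 11
Reactants: 15 ethyl (2E,4E)-5-[(3aS,6S,7aR)-6-(tert-butyldimethylsilyloxy)-4,4,7a-trimethyl-2-oxohexahydro-1,3-benzodioxol-3a-yl]-3-methylpenta-2,4-dienoate
Product: 16 (2E,4E)-5-[(1S,2R,4S)-4-(tert-butyldimethylsilyloxy)-1,2-dihydroxy-2,6,6-trimethylcyclohexyl]-3-methylpenta-2,4-dien-1-ol
Conditions: i-Bu2AlH (7 equiv), CH2Cl2, −78 → −20 °C; aq. potassium sodium tartrate
Reagents that add atoms: none
Why: Excess i-Bu2AlH reduces the dienoate to the allylic alcohol (1,2-reduction) and the cyclic carbonate to the free diol in one operation; no stereocentre is touched, and the neutral work-up protects the tertiary allylic C6 hydroxyl.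

Step 12
Reactants: 16 (2E,4E)-5-[(1S,2R,4S)-4-(tert-butyldimethylsilyloxy)-1,2-dihydroxy-2,6,6-trimethylcyclohexyl]-3-methylpenta-2,4-dien-1-ol
Product: 17 (2E,4E)-5-[(1S,2R,4S)-4-(tert-butyldimethylsilyloxy)-1,2-dihydroxy-2,6,6-trimethylcyclohexyl]-3-methylpenta-2,4-dienal
Conditions: [Cu(MeCN)4]OTf (5 mol %), 2,2'-bipyridine, TEMPO, N-methylimidazole, air, MeCN, rt
Reagents that add atoms: none
Why: Copper/nitroxyl aerobic alcohol oxidation is selective for primary alcohols and should leave the ditertiary cis-diol alone; active MnO2 is avoided on this compound because it can cleave cis-1,2-diols.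

Step 13
Reactants: 13 ethyl (2E,4E)-3-methyl-5-[(1S,4S,6R)-4-(tert-butyldimethylsilyloxy)-2,2,6-trimethyl-7-oxabicyclo[4.1.0]heptan-1-yl]penta-2,4-dienoate
Product: 18 ethyl (2E)-3-[(2R,6S,7aR)-6-(tert-butyldimethylsilyloxy)-4,4,7a-trimethyl-2,4,5,6,7,7a-hexahydro-1-benzofuran-2-yl]but-2-enoate
Conditions: camphorsulfonic acid (10 mol %), CH2Cl2, 0 °C → rt; chromatographic separation of the C8' epimers
Reagents that add atoms: none
Why: Acid-catalysed 5,6-epoxide to 5,8-epoxide (furanoid) rearrangement; the C6–O bond ionises to an allyl cation and the C5 oxygen, which keeps its configuration, closes on C8, while the absence of hydrogen on C1 and C5 excludes elimination. C8' is not controlled, so both epimers are expected; the 8'R isomer (C9' arm trans to the C5' methyl) is to be isolated by chromatography and the other epimer returned to the same acid for re-equilibration.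

Step 14
Reactants: 18 ethyl (2E)-3-[(2R,6S,7aR)-6-(tert-butyldimethylsilyloxy)-4,4,7a-trimethyl-2,4,5,6,7,7a-hexahydro-1-benzofuran-2-yl]but-2-enoate
Product: 19 (2E)-3-[(2R,6S,7aR)-6-(tert-butyldimethylsilyloxy)-4,4,7a-trimethyl-2,4,5,6,7,7a-hexahydro-1-benzofuran-2-yl]but-2-en-1-ol
Conditions: i-Bu2AlH, CH2Cl2, −78 °C; aq. potassium sodium tartrate
Reagents that add atoms: none
Why: 1,2-Reduction of the enoate with i-Bu2AlH at low temperature; the allylic ether at C8' is inert to the hydride and the work-up is neutral.

Step 15
Reactants: 19 (2E)-3-[(2R,6S,7aR)-6-(tert-butyldimethylsilyloxy)-4,4,7a-trimethyl-2,4,5,6,7,7a-hexahydro-1-benzofuran-2-yl]but-2-en-1-ol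
Product: 20 (2E)-3-[(2R,6S,7aR)-6-(tert-butyldimethylsilyloxy)-4,4,7a-trimethyl-2,4,5,6,7,7a-hexahydro-1-benzofuran-2-yl]but-2-enal
Conditions: MnO2, CH2Cl2, rt
Reagents that add atoms: none
Why: MnO2 oxidation of a primary allylic alcohol to the E-enal under neutral conditions, the standard entry to polyene aldehydes; this half has no diol that could be cleaved.

Step 16
Reactants: 21 (2E,4E,6E)-2,7-dimethylocta-2,4,6-trienedial
Product: 22 (2E,4E,6E)-2,7-dimethylocta-2,4,6-triene-1,8-diol
Conditions: NaBH4, MeOH/THF, 0 °C
Reagents that add atoms: none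
Why: Borohydride 1,2-reduction of both conjugated aldehyde groups; the triene is not reduced.

Step 17
Reactants: 22 (2E,4E,6E)-2,7-dimethylocta-2,4,6-triene-1,8-diol
Product: 23 (2E,4E,6E)-1,8-dibromo-2,7-dimethylocta-2,4,6-triene
Conditions: PBr3, pyridine (cat.), Et2O, −10 °C
Reagents that add atoms: phosphorus tribromide, BrP(Br)Br
Why: Conversion of the primary allylic alcohols into bromides with PBr3; low temperature keeps the substitution direct and the triene E.

Step 18
Reactants: 23 (2E,4E,6E)-1,8-dibromo-2,7-dimethylocta-2,4,6-triene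
Product: 24 tetraethyl [(2E,4E,6E)-2,7-dimethylocta-2,4,6-triene-1,8-diyl]bis(phosphonate)
Conditions: P(OEt)3, toluene, 110 °C
Reagents that add atoms: triethyl phosphite, CCOP(OCC)OCC
Why: Michaelis–Arbuzov reaction of the two primary allylic bromides with triethyl phosphite.

Step 19
Reactants: 20 (2E)-3-[(2R,6S,7aR)-6-(tert-butyldimethylsilyloxy)-4,4,7a-trimethyl-2,4,5,6,7,7a-hexahydro-1-benzofuran-2-yl]but-2-enal; 24 tetraethyl [(2E,4E,6E)-2,7-dimethylocta-2,4,6-triene-1,8-diyl]bis(phosphonate)
Product: 26 diethyl {(2E,4E,6E,8E,10E)-11-[(2R,6S,7aR)-6-(tert-butyldimethylsilyloxy)-4,4,7a-trimethyl-2,4,5,6,7,7a-hexahydro-1-benzofuran-2-yl]-2,7-dimethyldodeca-2,4,6,8,10-pentaen-1-yl}phosphonate, via bisphosphonate monoanion sodium salt 25 (not isolated)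
Conditions: 24 (4 equiv), NaN(SiMe3)2, THF, −78 °C; then 20 (slow addition), −78 → −20 °C
Reagents that add atoms: none
Why: Horner–Wadsworth–Emmons olefination of an allylic phosphonate anion with an enal, E-selective for the new C11'=C12' bond; the bisphosphonate is in excess and the aldehyde is added slowly so that one end reacts, and the neutral mono-olefination product is separated from recovered 24 by chromatography.

Step 20
Reactants: 26 diethyl {(2E,4E,6E,8E,10E)-11-[(2R,6S,7aR)-6-(tert-butyldimethylsilyloxy)-4,4,7a-trimethyl-2,4,5,6,7,7a-hexahydro-1-benzofuran-2-yl]-2,7-dimethyldodeca-2,4,6,8,10-pentaen-1-yl}phosphonate; 17 (2E,4E)-5-[(1S,2R,4S)-4-(tert-butyldimethylsilyloxy)-1,2-dihydroxy-2,6,6-trimethylcyclohexyl]-3-methylpenta-2,4-dienal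
Product: 28 3,3'-bis-O-(tert-butyldimethylsilyl) ether of the target, via phosphonate carbanion sodium salt 27 (not isolated)
Conditions: 26 (1.5 equiv), NaN(SiMe3)2, THF, −78 °C; then 17, −78 → 0 °C, in the dark
Reagents that add atoms: none
Why: A second Horner–Wadsworth–Emmons olefination forms C11=C12 with E preference; the anion carries no hydroxyl, the tertiary hydroxyls of 17 are too weakly acidic to quench the stabilised anion to a serious extent, and low temperature protects the C8'–O bond, as with the γ-alkoxy allyl phosphonate anions in routine use. Any Z isomer at the new bond or at C13=C14 can be equilibrated to all-E by gentle heating in the dark before purification.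

Step 21
Reactants: 28 3,3'-bis-O-(tert-butyldimethylsilyl) ether of the target
Product: 29 (all-E)-(3S,5R,6S,3'S,5'R,8'R)-5',8'-epoxy-5,6,5',8'-tetrahydro-β,β-carotene-3,5,6,3'-tetrol
Conditions: Bu4NF, THF, 0 °C → rt, in the dark
Reagents that add atoms: none
Why: Fluoride cleavage of the two secondary silyl ethers under basic, non-acidic conditions that neither the tertiary allylic alcohol nor the furanoid ether should object to; no stereocentre is involved.

## Compound list

1 | ketoisophorone (2,6,6-trimethylcyclohex-2-ene-1,4-dione) | CC1=CC(=O)CC(C)(C)C1=O | starting material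
2 | (6R)-2,2,6-trimethylcyclohexane-1,4-dione | O=C1C(C)(C)CC(=O)C[C@H]1C | intermediate
3 | (4R,6R)-4-hydroxy-2,2,6-trimethylcyclohexan-1-one | O=C1C(C)(C)C[C@H](O)C[C@H]1C | intermediate
4 | (4R,6R)-4-(tert-butyldimethylsilyloxy)-2,2,6-trimethylcyclohexan-1-one | O=C1C(C)(C)C[C@H](O[Si](C)(C)C(C)(C)C)C[C@H]1C | intermediate
5 | lithium (4R)-4-(tert-butyldimethylsilyloxy)-2,6,6-trimethylcyclohex-1-en-1-olate | [Li+].[O-]C1=C(C)C[C@@H](O[Si](C)(C)C(C)(C)C)CC1(C)C | intermediate
6 | (4R)-4-(tert-butyldimethylsilyloxy)-2,6,6-trimethylcyclohex-1-en-1-yl trifluoromethanesulfonate | CC1=C(OS(=O)(=O)C(F)(F)F)C(C)(C)C[C@H](O[Si](C)(C)C(C)(C)C)C1 | intermediate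
7 | methyl (4R)-4-(tert-butyldimethylsilyloxy)-2,6,6-trimethylcyclohex-1-ene-1-carboxylate | COC(=O)C1=C(C)C[C@@H](O[Si](C)(C)C(C)(C)C)CC1(C)C | intermediate
8 | [(4R)-4-(tert-butyldimethylsilyloxy)-2,6,6-trimethylcyclohex-1-en-1-yl]methanol | OCC1=C(C)C[C@@H](O[Si](C)(C)C(C)(C)C)CC1(C)C | intermediate
9 | [(1R,4S,6R)-4-(tert-butyldimethylsilyloxy)-2,2,6-trimethyl-7-oxabicyclo[4.1.0]heptan-1-yl]methanol (epoxide trans to the silyloxy group) | OC[C@]12C(C)(C)C[C@H](O[Si](C)(C)C(C)(C)C)C[C@@]1(C)O2 | intermediate
10 | (1S,4S,6R)-4-(tert-butyldimethylsilyloxy)-2,2,6-trimethyl-7-oxabicyclo[4.1.0]heptane-1-carbaldehyde | O=C[C@]12C(C)(C)C[C@H](O[Si](C)(C)C(C)(C)C)C[C@@]1(C)O2 | intermediate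
11 | triethyl (E)-3-methyl-4-phosphonocrotonate | CCOC(=O)/C=C(C)/CP(=O)(OCC)OCC | starting material
12 | lithium salt of the carbanion of 11 | [Li+].CCOC(=O)/C=C(C)/[CH-]P(=O)(OCC)OCC | intermediate
13 | ethyl (2E,4E)-3-methyl-5-[(1S,4S,6R)-4-(tert-butyldimethylsilyloxy)-2,2,6-trimethyl-7-oxabicyclo[4.1.0]heptan-1-yl]penta-2,4-dienoate (C15 5,6-epoxy dienoate) | CCOC(=O)/C=C(C)/C=C/[C@]12C(C)(C)C[C@H](O[Si](C)(C)C(C)(C)C)C[C@@]1(C)O2 | intermediate
14 | carbon dioxide | O=C=O | starting material
15 | ethyl (2E,4E)-5-[(3aS,6S,7aR)-6-(tert-butyldimethylsilyloxy)-4,4,7a-trimethyl-2-oxohexahydro-1,3-benzodioxol-3a-yl]-3-methylpenta-2,4-dienoate (5,6-cis cyclic carbonate) | CCOC(=O)/C=C(C)/C=C/[C@]12C(C)(C)C[C@H](O[Si](C)(C)C(C)(C)C)C[C@@]1(C)OC(=O)O2 | intermediate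
16 | (2E,4E)-5-[(1S,2R,4S)-4-(tert-butyldimethylsilyloxy)-1,2-dihydroxy-2,6,6-trimethylcyclohexyl]-3-methylpenta-2,4-dien-1-ol | OC/C=C(C)/C=C/[C@]1(O)C(C)(C)C[C@H](O[Si](C)(C)C(C)(C)C)C[C@@]1(C)O | intermediate
17 | (2E,4E)-5-[(1S,2R,4S)-4-(tert-butyldimethylsilyloxy)-1,2-dihydroxy-2,6,6-trimethylcyclohexyl]-3-methylpenta-2,4-dienal | O=C/C=C(C)/C=C/[C@]1(O)C(C)(C)C[C@H](O[Si](C)(C)C(C)(C)C)C[C@@]1(C)O | intermediate
18 | ethyl (2E)-3-[(2R,6S,7aR)-6-(tert-butyldimethylsilyloxy)-4,4,7a-trimethyl-2,4,5,6,7,7a-hexahydro-1-benzofuran-2-yl]but-2-enoate | CCOC(=O)/C=C(\C)[C@H]1C=C2C(C)(C)C[C@H](O[Si](C)(C)C(C)(C)C)C[C@@]2(C)O1 | intermediate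
19 | (2E)-3-[(2R,6S,7aR)-6-(tert-butyldimethylsilyloxy)-4,4,7a-trimethyl-2,4,5,6,7,7a-hexahydro-1-benzofuran-2-yl]but-2-en-1-ol | OC/C=C(\C)[C@H]1C=C2C(C)(C)C[C@H](O[Si](C)(C)C(C)(C)C)C[C@@]2(C)O1 | intermediate
20 | (2E)-3-[(2R,6S,7aR)-6-(tert-butyldimethylsilyloxy)-4,4,7a-trimethyl-2,4,5,6,7,7a-hexahydro-1-benzofuran-2-yl]but-2-enal | O=C/C=C(\C)[C@H]1C=C2C(C)(C)C[C@H](O[Si](C)(C)C(C)(C)C)C[C@@]2(C)O1 | intermediate
21 | (2E,4E,6E)-2,7-dimethylocta-2,4,6-trienedial | O=C/C(C)=C/C=C/C=C(\C)C=O | starting material
22 | (2E,4E,6E)-2,7-dimethylocta-2,4,6-triene-1,8-diol | OC/C(C)=C/C=C/C=C(\C)CO | intermediate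
23 | (2E,4E,6E)-1,8-dibromo-2,7-dimethylocta-2,4,6-triene | BrC/C(C)=C/C=C/C=C(\C)CBr | intermediate
24 | tetraethyl [(2E,4E,6E)-2,7-dimethylocta-2,4,6-triene-1,8-diyl]bis(phosphonate) | CCOP(=O)(OCC)C/C(C)=C/C=C/C=C(\C)CP(=O)(OCC)OCC | intermediate
25 | sodium salt of the monoanion of 24 | [Na+].CCOP(=O)(OCC)[CH-]/C(C)=C/C=C/C=C(\C)CP(=O)(OCC)OCC | intermediate
26 | diethyl {(2E,4E,6E,8E,10E)-11-[(2R,6S,7aR)-6-(tert-butyldimethylsilyloxy)-4,4,7a-trimethyl-2,4,5,6,7,7a-hexahydro-1-benzofuran-2-yl]-2,7-dimethyldodeca-2,4,6,8,10-pentaen-1-yl}phosphonate (C25 furanoid phosphonate) | CCOP(=O)(OCC)C/C(C)=C/C=C/C=C(C)/C=C/C=C(\C)[C@H]1C=C2C(C)(C)C[C@H](O[Si](C)(C)C(C)(C)C)C[C@@]2(C)O1 | intermediate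
27 | sodium salt of the carbanion of 26 | [Na+].CCOP(=O)(OCC)[CH-]/C(C)=C/C=C/C=C(C)/C=C/C=C(\C)[C@H]1C=C2C(C)(C)C[C@H](O[Si](C)(C)C(C)(C)C)C[C@@]2(C)O1 | intermediate
28 | (all-E)-(3S,5R,6S,3'S,5'R,8'R)-3,3'-bis(tert-butyldimethylsilyloxy)-5',8'-epoxy-5,6,5',8'-tetrahydro-β,β-carotene-5,6-diol | CC(/C=C/C=C(C)/C=C/[C@]1(O)C(C)(C)C[C@H](O[Si](C)(C)C(C)(C)C)C[C@@]1(C)O)=C\C=C\C=C(C)\C=C\C=C(/C)[C@H]1C=C2C(C)(C)C[C@H](O[Si](C)(C)C(C)(C)C)C[C@@]2(C)O1 | intermediate
29 | (all-E)-(3S,5R,6S,3'S,5'R,8'R)-5',8'-epoxy-5,6,5',8'-tetrahydro-β,β-carotene-3,5,6,3'-tetrol | CC(/C=C/C=C(C)/C=C/[C@]1(O)C(C)(C)C[C@H](O)C[C@@]1(C)O)=C\C=C\C=C(C)\C=C\C=C(/C)[C@H]1C=C2C(C)(C)C[C@H](O)C[C@@]2(C)O1 | target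

## Step count and least certain steps

Total step count: 21. Longest linear sequence: 15 steps (1–9, 13–15, 19–21). The left branch (10–12) joins at step 20 and the C10 branch (16–18) joins at step 19.

**Step 10 (key).** The most likely failure is slow or absent ionisation, because C6 is fully substituted and lies between two quaternary carbons. A second failure is leakage of the zwitterion to the dihydrofuran by attack of the C5 alkoxide on C8 if carboxylation is slow. A third is decarboxylative reversal if palladium is still present once the CO2 pressure is gone.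

**Step 13.** Closure at C8' is not face-selective, since both faces of the allyl cation are open, so roughly half of the material may have to be recycled and the epimers may separate poorly. In addition, the cation is conjugated with the ester, so ionisation may be sluggish and a semipinacol shift from C5 could compete.

Fallback: the rearrangement would be run at the alcohol oxidation level, setting out from 13 and returning at 19. Reduction of 13 with i-Bu2AlH gives the epoxy dienol F1. Its cation is a dienyl cation, so a trace of pyridinium p-toluenesulfonate in CH2Cl2 should suffice, and 19 is obtained after separation of the C8' epimers as alcohols.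

**Step 19.** The mono-olefination product 26 is more acidic than 24, so proton transfer to the excess anion can lead to a second olefination. Deprotonation of the enal 20 at a γ-position by the excess anion is a further loss.

Fallback: the statistical step would be replaced by one in which the symmetric partner becomes less reactive after the first reaction, setting out from 19 and returning at 26.
- CBr4/PPh3 gives the bromide F2.
- Sodium diethyl phosphite (Michaelis–Becker) gives the C15 phosphonate F3.
- F3 with NaN(SiMe3)2 and an excess of dialdehyde 21 gives the C25 aldehyde F4; this product is a poorer electrophile than 21.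
- NaBH4 gives the alcohol F5.
- CBr4/PPh3 gives the bromide F6.
- Sodium diethyl phosphite gives 26.

**Step 20.** Proton transfer from the two tertiary hydroxyls of 17 to anion 27 may stall the olefination. On long exposure, a vinylogous β-elimination of the C8' oxygen from the extended anion could open and re-close the dihydrofuran and scramble C8'. Z isomers at the new bond are a minor concern.

Fallback: the polarity of the last bond would be reversed so that the furanoid half is only ever the aldehyde, setting out from 17 and 24 and returning at 28. Aldehyde 17 is added slowly to an excess of 25 to give the left C25 phosphonate F7, with the diol free. F7 is then treated with NaN(SiMe3)2 (3.3 equiv) and 20, which forms C11'=C12' last and gives 28.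

Further compounds
F1 | step 13 | (2E,4E)-3-methyl-5-[(1S,4S,6R)-4-(tert-butyldimethylsilyloxy)-2,2,6-trimethyl-7-oxabicyclo[4.1.0]heptan-1-yl]penta-2,4-dien-1-ol | OC/C=C(C)/C=C/[C@]12C(C)(C)C[C@H](O[Si](C)(C)C(C)(C)C)C[C@@]1(C)O2
F2 | step 19 | allylic bromide from 19, (2R,6S,7aR)-2-[(2E)-4-bromobut-2-en-2-yl]-6-(tert-butyldimethylsilyloxy)-4,4,7a-trimethyl-2,4,5,6,7,7a-hexahydro-1-benzofuran | BrC/C=C(\C)[C@H]1C=C2C(C)(C)C[C@H](O[Si](C)(C)C(C)(C)C)C[C@@]2(C)O1
F3 | step 19 | C15 furanoid diethyl phosphonate from F2 | CCOP(=O)(OCC)C/C=C(\C)[C@H]1C=C2C(C)(C)C[C@H](O[Si](C)(C)C(C)(C)C)C[C@@]2(C)O1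
F4 | step 19 | C25 furanoid aldehyde, (2E,4E,6E,8E,10E)-11-(furanoid ring as in 26)-2,7-dimethyldodeca-2,4,6,8,10-pentaenal | O=C/C(C)=C/C=C/C=C(C)/C=C/C=C(\C)[C@H]1C=C2C(C)(C)C[C@H](O[Si](C)(C)C(C)(C)C)C[C@@]2(C)O1
F5 | step 19 | C25 furanoid alcohol from F4 | OC/C(C)=C/C=C/C=C(C)/C=C/C=C(\C)[C@H]1C=C2C(C)(C)C[C@H](O[Si](C)(C)C(C)(C)C)C[C@@]2(C)O1
F6 | step 19 | C25 furanoid bromide from F5 | BrC/C(C)=C/C=C/C=C(C)/C=C/C=C(\C)[C@H]1C=C2C(C)(C)C[C@H](O[Si](C)(C)C(C)(C)C)C[C@@]2(C)O1
F7 | step 20 | left C25 phosphonate, diethyl {(2E,4E,6E,8E,10E,12E)-13-[(1S,2R,4S)-4-(tert-butyldimethylsilyloxy)-1,2-dihydroxy-2,6,6-trimethylcyclohexyl]-2,7,11-trimethyltrideca-2,4,6,8,10,12-hexaen-1-yl}phosphonate | CCOP(=O)(OCC)C/C(C)=C/C=C/C=C(C)/C=C/C=C(C)/C=C/[C@]1(O)C(C)(C)C[C@H](O[Si](C)(C)C(C)(C)C)C[C@@]1(C)O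
A1 | alternative 1 | (5'R,8'R)-furanoid C15 acetate, C3' silyl ether | CC(=O)OC/C=C(\C)[C@H]1C=C2C(C)(C)C[C@H](O[Si](C)(C)C(C)(C)C)C[C@@]2(C)O1
A2 | alternative 1 | allenic C15 acetate with free C5' hydroxyl (C6'=C7'=C8' allene, C9' arm on the C4' side) | CC(=O)OC/C=C(\C)C=[C@]=C1C(C)(C)C[C@H](O[Si](C)(C)C(C)(C)C)C[C@@]1(C)O
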